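**Retrosynthetic overview**
- The target is 4-hydroxy-6-styryl-2-pyrone carrying a trans-3-methyl-6-isopropylcyclohex-2-enyl group at pyrone C3. The pyrone ring is bought as 4-hydroxy-6-methyl-2-pyrone and styrylated first; the carbocycle is made last.
- Enabling feature: in the cyclohexene ring, the sp3 carbon that holds pyrone C3 is bonded to the olefinic CH, and the olefinic C(CH3) closes the same six-carbon loop. The array pyrone C3–CH–CH=C(CH3) therefore maps onto a Michael donor, the β- and α-carbons of an enoyl unit, and a methyl ketone. The olefinic H marks where an acyl carbon can leave as CO2.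
- Key disconnection: the C(CH3)=CH bond (aldol, β-lactone, loss of CO2) is cut together with the pyrone C3–ring bond (Michael). This gives acyclic (2E,4R)-4-isopropyl-7-oxooct-2-enal and 4-hydroxy-6-styryl-2-pyrone, joined in one oxidative carbene-catalysed cascade.
- The keto enal comes from Wittig two-carbon homologation of (R)-2-isopropyl-5-oxohexanal. That aldehyde comes from the enamine-catalysed Michael addition of isovaleraldehyde to methyl vinyl ketone, which sets the isopropyl-bearing centre.
- Ring order: pyrone (commercial), then a temporary δ-lactone, then the cyclohexane with a temporary β-lactone, then the cyclohexene.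

Key step: step 5

The enantiomer of the triazolium salt in step 5 is chosen so that it directs the pyrone to the face of the enoyl β-carbon that gives the R centre of 12; a trial run stopped at the δ-lactone stage shows the sense, and both enantiomers of the salt are equally available.

Step 1
Reactants: 1 3-methylbutanal (isovaleraldehyde); 2 but-3-en-2-one (methyl vinyl ketone)
Product: 3 (2R)-5-oxo-2-(propan-2-yl)hexanal
Conditions: (R)-2-[methoxy(diphenyl)methyl]pyrrolidine (5 mol %), ethyl 3,4-dihydroxybenzoate (20 mol %), neat, 4 °C
Reagents that add atoms: none
Why: Enamine-catalysed asymmetric Michael addition of an aldehyde to a vinyl ketone, in which the CPh2OMe group of the (R)-catalyst shields one face of the E-enamine of 1 so that 2, activated by hydrogen bonding to the catechol, should add to the open face and give the R centre.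

Step 2
Reactants: 3 (2R)-5-oxo-2-(propan-2-yl)hexanal; 4 (triphenylphosphoranylidene)acetaldehyde
Product: 5 (2E,4R)-7-oxo-4-(propan-2-yl)oct-2-enal
Conditions: toluene, 60 °C
Reagents that add atoms: none
Why: Wittig olefination with a stabilised ylide, which should be E-selective, should take the aldehyde in preference to the methyl ketone, and is neutral enough to leave the adjacent stereocentre untouched.

Step 3
Reactants: 6 4-hydroxy-6-methyl-2H-pyran-2-one; 7 benzaldehyde
Product: 8 4-hydroxy-6-(2-hydroxy-2-phenylethyl)-2H-pyran-2-one (racemic carbinol)
Conditions: LiN(iPr)2 (2.2 equiv), THF, −78 °C; PhCHO, −78 to 0 °C; aq. HCl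
Reagents that add atoms: none
Why: Aldol addition of a dianion, in which the second deprotonation takes place at the 6-methyl group, this more basic vinylogous carbanion reacts first, and the new carbinol centre forms as a racemate that step 4 removes.

Step 4
Reactants: 8 4-hydroxy-6-(2-hydroxy-2-phenylethyl)-2H-pyran-2-one
Product: 9 4-hydroxy-6-[(E)-2-phenylethenyl]-2H-pyran-2-one
Conditions: TsOH·H2O (10 mol %), toluene–1,4-dioxane, reflux, azeotropic removal of water
Reagents that add atoms: none
Why: Acid-catalysed dehydration of a benzylic alcohol, which should give the E-alkene because that isomer is conjugated with both the phenyl and the pyrone ring.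

Step 5
Reactants: 5 (2E,4R)-7-oxo-4-(propan-2-yl)oct-2-enal; 9 4-hydroxy-6-[(E)-2-phenylethenyl]-2H-pyran-2-one
Product: 12 4-hydroxy-3-[(1R,6R)-3-methyl-6-(propan-2-yl)cyclohex-2-en-1-yl]-6-[(E)-2-phenylethenyl]-2H-pyran-2-one (target), via enol δ-lactone 10 (not isolated), via cis-fused β-lactone 11 (not isolated)
Conditions: cis-2-(2,4,6-trimethylphenyl)-5a,10b-dihydro-4H,6H-indeno[2,1-b][1,2,4]triazolo[4,3-d][1,4]oxazin-2-ium chloride (15 mol %; enantiomer chosen for the (1R,6R) product), DBU (1.0 equiv), LiCl (1.0 equiv), 3,3',5,5'-tetra-tert-butyl-4,4'-diphenoquinone (1.05 equiv), 4 Å MS, THF–toluene, 23 °C, then 110 °C (sealed tube)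
Reagents that add atoms: none
Why: Proposed new method: carbene plus diphenoquinone should convert 5 into its α,β-unsaturated acyl azolium ion, C3 of the pyronate of 9 adds to the β-carbon, the adduct rests as enol δ-lactone 10 (a vinylogous anhydride that the carbene can reopen), the azolium enolate released from it adds to the LiCl-activated methyl ketone, the tertiary alkoxide takes over the acyl group to give β-lactone 11, and at 110 °C 11 loses CO2 by a concerted retro-[2+2], so that the C=C stands exactly between the two carbons joined in the aldol event. The closest known reaction types are the carbene- or isothiourea-catalysed Michael/aldol/β-lactonisation/decarboxylation cascades of unsaturated acyl azolium and acyl ammonium ions, the carbene activation of aryl esters as enolate precursors, and the thermal β-lactone-to-alkene extrusion; beyond precedent are the tethering of the ketone to the acyl partner and the passage of a protic 1,3-dicarbonyl donor beyond the dihydropyranone stage. Modes of closure: temporary δ-lactone 6-exo-trig (O-acylation), carbocycle 6-(enolexo)-exo-trig (aldol), temporary β-lactone 4-exo-trig (acyl transfer), and both temporary rings are gone in 12. The pyrone-bearing centre is set in the Michael event by the indane wall of the chiral acyl azolium ion (catalyst control over the weak bias of the neighbouring isopropyl-bearing centre) and is proof-read at ring closure, where only the trans isomer reaches a chair with pyronyl and isopropyl both equatorial while the Michael step stays reversible; the two further centres of 11 (cis fusion enforced by the four-membered ring) vanish with CO2. Needed are C- over O-attack of the pyronate (O-acylation is reversible under carbene catalysis), enolisation at the acyl azolium CH2 and not at the ketone (only the former is acidified by the azolium group, and DBU is buffered by the pyrone OH), no more than one equivalent of oxidant (so that the enolate is not oxidised), and a single alkene position, which the 1,7-distance between acyl carbon and ketone carbon in 5 and the regiospecific loss of CO2 secure.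

**Compound list**
1 | 3-methylbutanal (isovaleraldehyde) | CC(C)CC=O | starting material
2 | but-3-en-2-one (methyl vinyl ketone) | CC(=O)C=C | starting material
3 | (2R)-5-oxo-2-(propan-2-yl)hexanal | O=C[C@@H](C(C)C)CCC(C)=O | intermediate
4 | (triphenylphosphoranylidene)acetaldehyde | O=CC=P(c1ccccc1)(c1ccccc1)c1ccccc1 | starting material
5 | (2E,4R)-7-oxo-4-(propan-2-yl)oct-2-enal | O=C/C=C/[C@@H](C(C)C)CCC(C)=O | intermediate
6 | 4-hydroxy-6-methyl-2H-pyran-2-one | Cc1cc(O)cc(=O)o1 | starting material
7 | benzaldehyde | O=Cc1ccccc1 | starting material
8 | 4-hydroxy-6-(2-hydroxy-2-phenylethyl)-2H-pyran-2-one (racemic) | O=c1cc(O)cc(CC(O)c2ccccc2)o1 | intermediate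
9 | 4-hydroxy-6-[(E)-2-phenylethenyl]-2H-pyran-2-one | O=c1cc(O)cc(/C=C/c2ccccc2)o1 | intermediate
10 | (4S)-4-[(3R)-2-methyl-6-oxoheptan-3-yl]-7-[(E)-2-phenylethenyl]-3,4-dihydro-2H,5H-pyrano[4,3-b]pyran-2,5-dione (enol δ-lactone) | O=C1C[C@@H]([C@@H](C(C)C)CCC(C)=O)c2c(O1)cc(/C=C/c1ccccc1)oc2=O | intermediate
11 | 4-hydroxy-3-[(1S,2R,3R,6R)-6-methyl-8-oxo-3-(propan-2-yl)-7-oxabicyclo[4.2.0]octan-2-yl]-6-[(E)-2-phenylethenyl]-2H-pyran-2-one (cis-fused β-lactone, lactone carbonyl trans to the pyronyl group; its lactone-face epimer would give the same alkene) | C[C@]12OC(=O)[C@H]1[C@H](c1c(O)cc(/C=C/c3ccccc3)oc1=O)[C@@H](C(C)C)CC2 | intermediate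
12 | 4-hydroxy-3-[(1R,6R)-3-methyl-6-(propan-2-yl)cyclohex-2-en-1-yl]-6-[(E)-2-phenylethenyl]-2H-pyran-2-one (pyronyl and isopropyl trans) | CC1=C[C@H](c2c(O)cc(/C=C/c3ccccc3)oc2=O)[C@@H](C(C)C)CC1 | target

Total step count: 5. Longest linear sequence: 3 (steps 1, 2, 5, or equally steps 3, 4, 5).

**Steps most likely to fail**

1. **Step 5.**
   - What may go wrong: the cascade may stall at the enol δ-lactone stage, either because re-acylation of the carbene is slow or because the azolium enolate is protonated faster than it adds to the ketone. Facial selectivity in the Michael event may be poor. γ-Deprotonation of the unsaturated acyl azolium ion may erode the isopropyl-bearing centre. Base may open the β-lactone by elimination before CO2 is lost.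
   - Fallback (known chemistry), setting out from 5 and 9 and coming back at 12: iminium-catalysed Michael addition of 9 to 5 with (S)-2-[diphenyl(trimethylsilyloxy)methyl]pyrrolidine and benzoic acid in CH2Cl2 should give the adduct as the lactol F1. The catalyst shields one face of the s-trans E-iminium ion, and attack on the open face gives the same configuration at the pyrone-bearing carbon. Heating with pyrrolidinium acetate in toluene under azeotropic removal of water should close the same ring bond by enamine aldol condensation onto the methyl ketone, giving the cyclohexenecarbaldehyde F2. Tsuji–Wilkinson decarbonylation with RhCl(PPh3)3 (1 equiv, toluene or benzonitrile, reflux) then removes the formyl group without moving the alkene and gives 12.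

2. **Step 2.**
   - What may go wrong: olefination of the hindered α-branched aldehyde may be slow, and enolisation during that time may erode the α-centre. The product enal may also be olefinated a second time.
   - Fallback, setting out from 3 and coming back at 5: aldehyde-selective, non-basic methylenation (CH2I2, Zn, Ti(OiPr)4, THF) should give the terminal alkene F3. Cross-metathesis of F3 with (E)-but-2-enal (second-generation Hoveyda–Grubbs catalyst, CH2Cl2, 40 °C) should then deliver the E-enal 5.

3. **Step 1.**
   - What may go wrong: facial selectivity may be insufficient or turnover slow with the β-branched aldehyde. Self-aldol of 1 and intramolecular aldol cyclisation of the product may occur during a long reaction time.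
   - Fallback, setting out from 1 and coming back at 3: condensation of 1 with (S)-1-amino-2-(methoxymethyl)pyrrolidine gives the SAMP hydrazone F4. Deprotonation with LiN(iPr)2 and alkylation of the chelated azaenolate with 2-(2-iodoethyl)-2-methyl-1,3-dioxolane (THF, −100 °C) should give the R-configured alkylated hydrazone F5 under auxiliary control. Ozonolysis (O3, CH2Cl2, −78 °C) frees the ketal aldehyde F6, and SiO2 with aqueous oxalic acid in CH2Cl2 removes the dioxolane to give 3.

**Further compounds**
F1 | step 5 | (4S)-2-hydroxy-4-[(3R)-2-methyl-6-oxoheptan-3-yl]-7-[(E)-2-phenylethenyl]-3,4-dihydro-2H,5H-pyrano[4,3-b]pyran-5-one (lactol, anomeric mixture) | OC1C[C@@H]([C@@H](C(C)C)CCC(C)=O)c2c(O1)cc(/C=C/c1ccccc1)oc2=O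
F2 | step 5 | (5R,6R)-6-{4-hydroxy-2-oxo-6-[(E)-2-phenylethenyl]-2H-pyran-3-yl}-2-methyl-5-(propan-2-yl)cyclohex-1-ene-1-carbaldehyde | CC1=C(C=O)[C@H](c2c(O)cc(/C=C/c3ccccc3)oc2=O)[C@@H](C(C)C)CC1
F3 | step 2 | (5R)-5-(propan-2-yl)hept-6-en-2-one | C=C[C@@H](C(C)C)CCC(C)=O
F4 | step 1 | (2S)-2-(methoxymethyl)-N-[(E)-3-methylbutylidene]pyrrolidin-1-amine | COC[C@@H]1CCCN1/N=C/CC(C)C
F5 | step 1 | (2S)-2-(methoxymethyl)-N-{(1E,2R)-3-methyl-2-[2-(2-methyl-1,3-dioxolan-2-yl)ethyl]butylidene}pyrrolidin-1-amine | COC[C@@H]1CCCN1/N=C/[C@@H](C(C)C)CCC1(C)OCCO1
F6 | step 1 | (2R)-3-methyl-2-[2-(2-methyl-1,3-dioxolan-2-yl)ethyl]butanal | O=C[C@@H](C(C)C)CCC1(C)OCCO1
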